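Do not assume that the warmest flask holds the most J: warmth speeds the ways out of J as well as the way in.

| setting | zeta | alpha | eta | delta |
|---|---|---|---|---|
| E | 5.0 mM | 5.0 mM | 5.0 mM | 5.0 mM |
| D | 2 mol% | 2 mol% | 2 mol% | 2 mol% |
| temperature | −35 °C | 5 °C | −15 °C | 25 °C |
| time | 3.0 min | 3.0 min | 3.0 min | 3.0 min |

* the flask with the highest amount of J, in percent of the E charged ("all alike" if they lie within 1.5 percentage points) (zeta / alpha / eta / delta / all alike)
* final J, as a percentage of the E charged, in zeta
* final J, as a percentage of the E charged, in alpha
* final J, as a percentage of the E charged, in eta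
* final J, as a percentage of the E charged, in delta

- for J the Z are counted in
- as a solid, counted per litre of solution: Z
- the list of constants is for 25 °C, to be carried to other temperatures by the activation energies and enthalpies
- in a conversion Q counts as not yet reacted

    E ⇌ Q (K1 = 0.283, k1 = 0.167 s⁻¹, Ea1 = 81.0 kJ mol⁻¹, ΔH1 = 25.0 kJ mol⁻¹)
    E + D ⇌ D + J (K2 = 1.12, k2 = 320 M⁻¹ s⁻¹, Ea2 = 46.0 kJ mol⁻¹, ΔH2 = 12.0 kJ mol⁻¹)
    D + Q → D + G (k3 = 401 M⁻¹ s⁻¹, Ea3 = 37.0 kJ mol⁻¹)
    J ⇌ X (K4 = 1.1, k4 = 0.00361 s⁻¹, Ea4 = 75.0 kJ mol⁻¹, ΔH4 = −68.0 kJ mol⁻¹)
    Z ⇌ J, rate k5*(cs5 - [J]) while solid is left; crystals form when [J] > cs5 (cs5 = 2.2 mM, k5 = 5.82 s⁻¹)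
    (constants at 25 °C)

E changes into J reversibly on D; E also turns reversibly into Q, which D carries on to G; J turns reversibly into X, and J crystallises as Z above its solubility. Freeze what does not move: D is given back by each step it enters, so hold it at 0.100 mM. The exchange of E and J then becomes pseudo-first-order. Its equilibrium ratio of J to E, carried to each temperature, is 0.331 in zeta, 0.529 in eta, 0.791 in alpha and 1.12 in delta. Add the forward and back constants and divide ln(2) by the sum: alpha gets 0.605 min. Keep this as the exchange half-life, the time in which E and J close half of their gap to the equilibrium ratio. Zeta has 9.62 min, longer than the run; eta has 2.21 min; delta has 0.191 min.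

For a ceiling, ignore Q, G and X: take the share of the charge the ratio allows, times the part of the gap closed in 3.0 min. That gives 4.83% in zeta, 21.1% in eta and 42.7% in alpha. Delta's gap closes early, so its ceiling, 52.8%, says little. For delta take instead an estimate, which is no bound: ignore X, hold Q at its equilibrium ratio to E and let the pool leak to G, which gives 19.9%.

For a floor, overcharge the losses: add a one-way leak to X as well. That gives 4.74% in zeta, 19.7% in eta, 32.3% in alpha and 14.7% in delta. Alpha's floor stands above the ceilings of zeta and eta and above delta's estimate, so I commit to alpha. The ceilings of zeta, eta and alpha and the estimate for delta stay under the solubility, 44.0% of the charge, so I expect no Z.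

The forecast names alpha, with 4.8% in zeta, 33.5% in alpha, 20.3% in eta and 16.8% in delta, on the ground that “The cold flasks are kinetically limited”. These are its own numbers, not mine; those for zeta, alpha and eta lie inside my brackets, and the one for delta lies between my floor and my estimate.

The simulation gives 4.81% in zeta, 33.4% in alpha, 20.1% in eta and 17.7% in delta, and the highest is alpha.

In alpha the exchange half-life of 0.605 min is far shorter than the run, the reading of J over E at the end is 0.784 against the ratio 0.791, and dissolved J is made at 0.241 of the rate at which it is used. The same flask run at −10 °C has the ratio 0.588, an exchange half-life of 1.58 min and a ceiling of 27.1%, and it holds 25.2% of J.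

The numbers were drawn at random within sensible limits; the rest is arithmetic.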